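A direct plan would formylate 1,2,3,4-tetramethoxybenzene A1 by ortho-lithiation and DMF to 2,3,4,5-tetramethoxybenzaldehyde A2, condense A2 with 2'-hydroxy-3',4',6'-trimethoxyacetophenone A3 to the 2'-hydroxychalcone A4, and close ring C with I2/DMSO through the flavanone A5.
Its weak points would be:
- The lithiation/formylation of A1 would spend a stoichiometric organolithium step only to put a one-carbon handle on ring B; the conversion of A1 into A2 builds no part of the core.
- The Claisen–Schmidt condensation would be slow: the acetyl group of A3 sits between two ortho substituents, is deactivated by three donor groups and reacts as a chelated phenoxide, so days in strong base and partial closure of A4 to A5 would give mixtures.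
- The oxidative ring closure would expose two very electron-rich rings to iodine and HI at 120 °C: iodination at C6 of ring A and cleavage of the 5-methoxy group peri to the carbonyl are likely, and the C2 stereocentre of A5 would be made only to be destroyed.

**Retrosynthetic overview**
Ring C would be closed first, on ring A alone: ketone 1 → enaminone 3 → 5,7,8-trimethoxychromone 5 (O1–C2 closure; C2 comes from an amide acetal).
Key disconnection: the C2–C1' bond between pyranone ring C and ring B, made last by twofold C–H coupling of C2–H of 5 with 1,2,3,4-tetramethoxybenzene 6, giving flavone 9.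
Feature used: ring B is a 2,3,4,5-tetramethoxyphenyl group; its parent arene 6 has only two C–H bonds (C5–H, C6–H), equivalent by symmetry, so C–H palladation can only give C1'.
This would avoid the formylation of ring B, the aldol at the hindered ketone, iodine at 120 °C on electron-rich rings and the transient C2 stereocentre.

Key step: step 3

Assumption: ketone 1 and arene 6 are catalogue compounds and are used as bought.

Step 1
Reactants: 1 2'-hydroxy-3',4',6'-trimethoxyacetophenone
Product: 3 (E)-3-(dimethylamino)-1-(2-hydroxy-3,4,6-trimethoxyphenyl)prop-2-en-1-one, via N,O-acetal adduct 2 (not isolated)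
Conditions: DMF-DMA (3 equiv), toluene, 100 °C, 4 h
Reagents that add atoms: N,N-dimethylformamide dimethyl acetal, COC(OC)N(C)C
Why: Amide acetal condensation (enaminone formation), in which the acetal ionises to a methoxymethyleneiminium ion, the enol of the methyl ketone adds to it to give adduct 2, and loss of methanol should give the push-pull enaminone with the thermodynamic E geometry while the chelated 2'-hydroxy group stays free; no stereocentre is formed.

Step 2
Reactants: 3 (E)-3-(dimethylamino)-1-(2-hydroxy-3,4,6-trimethoxyphenyl)prop-2-en-1-one
Product: 5 5,7,8-trimethoxy-4H-chromen-4-one, via 2-(dimethylamino)chromanone 4 (not isolated)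
Conditions: conc. HCl, CH2Cl2, 40 °C, 2 h
Reagents that add atoms: none
Why: Acid-promoted chromone ring closure, in which 6-endo-trig oxa-Michael addition of the phenol to the protonated enaminone gives aminal 4 and elimination of dimethylamine (addition–elimination at a vinylogous amide) should give the aromatic pyranone ring C, the aryl methyl ethers being stable to HCl at 40 °C; the stereocentre of 4 is lost.

Step 3
Reactants: 5 5,7,8-trimethoxy-4H-chromen-4-one; 6 1,2,3,4-tetramethoxybenzene
Product: 9 5,7,8-trimethoxy-2-(2,3,4,5-tetramethoxyphenyl)-4H-chromen-4-one, via arylpalladium pivalate 7 (not isolated), via palladated flavanone 8 (not isolated)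
Conditions: Pd(OCOCF3)2 (15 mol %), AgOAc (3 equiv), CsO2CCMe3 (1 equiv), arene 6 (10 equiv), Me3CCO2H, 100 °C, 24 h
Reagents that add atoms: none
Why: Twofold C–H (dehydrogenative, Fujiwara–Moritani-type) coupling: carboxylate-assisted electrophilic palladation of arene 6 by divalent palladium gives arylpalladium pivalate 7, syn-carbopalladation of the C2=C3 bond of chromone 5 places the aryl group on C2 and palladium on C3 (palladium enolate 8), and β-hydride elimination after equilibration through the O-bound enolate restores the C2=C3 double bond, the zerovalent palladium being reoxidised by AgOAc. The closest known reaction types are the palladium-catalysed oxidative C2-arylation of chromones with simple arenes in pivalic acid and the oxidative Heck arylation of chromones with arylboronic acids, both of which give flavones. No ring is closed: the step joins ring B to C2 of the preformed pyranone ring C and so completes the 2-arylchromone skeleton in one operation, and no stereocentre remains because the two centres of 8 are lost on elimination. Site selectivity on ring B needs no control, because C5–H and C6–H of 6 are its only C–H bonds and are equivalent by symmetry, each ortho to one methoxy group and para to another and therefore reactive towards electrophilic palladation. On the chromone the aryl group should go to C2 because insertion puts palladium α to the carbonyl group as an enolate, C6–H of ring A is shielded by its two flanking methoxy groups, and the product has no C2–H left. The tenfold excess of 6 (recoverable) should favour cross-coupling, at the price of some biaryl from 6.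

**Compound list**
1 | 2'-hydroxy-3',4',6'-trimethoxyacetophenone, i.e. 1-(2-hydroxy-3,4,6-trimethoxyphenyl)ethan-1-one | CC(=O)c1c(O)c(OC)c(OC)cc1OC | starting material
2 | 3-(dimethylamino)-1-(2-hydroxy-3,4,6-trimethoxyphenyl)-3-methoxypropan-1-one, racemic, formed in situ | COC(CC(=O)c1c(O)c(OC)c(OC)cc1OC)N(C)C | intermediate
3 | (E)-3-(dimethylamino)-1-(2-hydroxy-3,4,6-trimethoxyphenyl)prop-2-en-1-one | CN(C)/C=C/C(=O)c1c(O)c(OC)c(OC)cc1OC | intermediate
4 | 2-(dimethylamino)-5,7,8-trimethoxychroman-4-one, racemic, formed in situ | CN(C)C1CC(=O)c2c(OC)cc(OC)c(OC)c2O1 | intermediate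
5 | 5,7,8-trimethoxy-4H-chromen-4-one | O=c1ccoc2c(OC)c(OC)cc(OC)c12 | intermediate
6 | 1,2,3,4-tetramethoxybenzene | COc1ccc(OC)c(OC)c1OC | starting material
7 | (2,3,4,5-tetramethoxyphenyl)palladium pivalate, formed in situ, further ligands omitted | CC(C)(C)C(=O)O[Pd]c1cc(OC)c(OC)c(OC)c1OC | intermediate
8 | [5,7,8-trimethoxy-4-oxo-2-(2,3,4,5-tetramethoxyphenyl)chroman-3-yl]palladium pivalate, racemic, aryl and palladium cis from syn insertion (one enantiomer drawn), formed in situ | COc1cc([C@H]2Oc3c(OC)c(OC)cc(OC)c3C(=O)[C@H]2[Pd]OC(=O)C(C)(C)C)c(OC)c(OC)c1OC | intermediate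
9 | 5,7,8-trimethoxy-2-(2,3,4,5-tetramethoxyphenyl)-4H-chromen-4-one (5,7,8,2',3',4',5'-heptamethoxyflavone), achiral | COc1cc(-c2cc(=O)c3c(OC)cc(OC)c(OC)c3o2)c(OC)c(OC)c1OC | target

**Step count and risks**
Total steps: 3. Longest linear sequence: 3 steps (1 → 3 → 5 → 9); arene 6 enters in step 3 as bought.

Steps most likely to fail:

1. Step 3. Homocoupling and pivaloxylation of the electron-rich arene could consume the arylpalladium species faster than it inserts into the hindered, donor-substituted C2=C3 bond. Competing palladation at C3–H or C6–H of the chromone and early precipitation of palladium metal could also stall the coupling. Fallback, from 5 and 6 back to 9 by deprotonative metalation and cross-coupling: arene 6 would be iodinated at its only kind of position (N-iodosuccinimide, CF3CO2H cat., MeCN) to 1-iodo-2,3,4,5-tetramethoxybenzene F1. Chromone 5 would be zincated at C2 with TMPZnCl·LiCl (TMP = 2,2,6,6-tetramethylpiperidide; THF, no added Lewis acid) to (5,7,8-trimethoxy-4-oxo-4H-chromen-2-yl)zinc chloride F2. Negishi coupling of F2 with F1 (Pd(OAc)2, SPhos, THF, 50 °C) should then give 9.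

2. Step 1. O-Methylation of the phenol by the amide acetal, or incomplete condensation at the doubly ortho-substituted, electron-rich acetyl group, could lower the throughput. Fallback, from 1 back to 5 by Claisen formylation: 1 with ethyl formate and NaH in THF, then acidification, should give 2-hydroxy-5,7,8-trimethoxychroman-4-one F3, the cyclic hemiacetal of the β-ketoaldehyde. Dehydration of F3 with HCl in AcOH should give chromone 5, bypassing enaminone 3.

3. Step 2. Hydrolysis of the enaminone by the aqueous acid, followed by deformylation back to the methyl ketone, could compete with ring closure. Fallback, from 3 back to 5 by an irreversible electrophile-triggered closure: 3 with I2 in CHCl3 at room temperature should give 3-iodo-5,7,8-trimethoxy-4H-chromen-4-one F4 by α-iodination, ring closure and loss of dimethylamine. Hydrodeiodination of F4 (HCO2Na, Pd(PPh3)4 cat., DMF, 80 °C) should then give 5.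

**Further compounds**
F1 | step 3 | 1-iodo-2,3,4,5-tetramethoxybenzene | COc1cc(I)c(OC)c(OC)c1OC
F2 | step 3 | (5,7,8-trimethoxy-4-oxo-4H-chromen-2-yl)zinc chloride, LiCl-complexed in solution, formed in situ | O=c1cc([Zn]Cl)oc2c(OC)c(OC)cc(OC)c12
F3 | step 1 | 2-hydroxy-5,7,8-trimethoxychroman-4-one, racemic | OC1CC(=O)c2c(OC)cc(OC)c(OC)c2O1
F4 | step 2 | 3-iodo-5,7,8-trimethoxy-4H-chromen-4-one | O=c1c(I)coc2c(OC)c(OC)cc(OC)c12
A1 | direct plan | 1,2,3,4-tetramethoxybenzene | COc1ccc(OC)c(OC)c1OC
A2 | direct plan | 2,3,4,5-tetramethoxybenzaldehyde | O=Cc1cc(OC)c(OC)c(OC)c1OC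
A3 | direct plan | 2'-hydroxy-3',4',6'-trimethoxyacetophenone | CC(=O)c1c(O)c(OC)c(OC)cc1OC
A4 | direct plan | (E)-1-(2-hydroxy-3,4,6-trimethoxyphenyl)-3-(2,3,4,5-tetramethoxyphenyl)prop-2-en-1-one | COc1cc(/C=C/C(=O)c2c(O)c(OC)c(OC)cc2OC)c(OC)c(OC)c1OC
A5 | direct plan | 5,7,8-trimethoxy-2-(2,3,4,5-tetramethoxyphenyl)chroman-4-one, racemic | COc1cc(C2CC(=O)c3c(OC)cc(OC)c(OC)c3O2)c(OC)c(OC)c1OC
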